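**Plan**
Cuts: the four O–CH3 masks of the catechols, then the pyrrole N–CH2 bond of the propyl linker, then the two pyrrole C3/C4–quinoline C5 bonds. In the amine half the cuts are N1–C2 of the azecane, then N1–C10 and C4–C5 of the open chain.
Enabling feature: in the ten-membered azecane ring the only stereocentre, C3, bears a methyl group and lies beta to N1, with just the C2 methylene between them. This N1–C2H2–C3H(CH3) unit is what remains after H adds to C3 and N1 adds to C2 of a 2-methylalk-1-ene in the anti-Markovnikov sense.
Forward, amine half: C4–C5 by copper-catalysed Grignard coupling, C10–N1 by amination, N1 made electrophilic as its O-benzoate, then closure of the azecane (the only ring that is built) at N1–C2 under chiral copper hydride catalysis.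
Forward, aromatic half: the quinoline and pyrrole rings are bought. C5 bromination, borylation and a twofold Suzuki–Miyaura coupling on a 3,4-dibromopyrrole join them.
Union: the linker alcohol is unmasked and chlorinated, the pyrrole nitrogen is alkylated, and BBr3 frees the four phenols.
Stereochemistry: C3 (S) comes only from the enantiomer of DTBM-SEGPHOS on copper, which decides the alkene face that receives hydride. No later step touches C3.

Key step: step 4

Assumption: (R)-DTBM-SEGPHOS is written as the antipode that leads to (S)-C3. The sense of induction is to be checked on the ring-closed amine, and the (S)-ligand takes its place if hydride goes to the other face.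
Assumption: the two pyrrole–quinoline axes are taken as not configurationally fixed, since the target structure carries no axial descriptor.

Step 1
Reactants: 1 2-methylallylmagnesium chloride; 2 1-bromo-6-chlorohexane
Product: 3 9-chloro-2-methylnon-1-ene
Conditions: Li2CuCl4 (3 mol %), THF, −10 °C to rt
Reagents that add atoms: none
Why: Kochi-type copper-catalysed sp3–sp3 coupling of a Grignard reagent with a primary alkyl bromide, in which C–Br reacts far faster than C–Cl and the symmetric methallyl nucleophile gives the same product from either allyl terminus.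

Step 2
Reactants: 3 9-chloro-2-methylnon-1-ene; 4 3-(benzyloxy)propan-1-amine
Product: 5 N-[3-(benzyloxy)propyl]-8-methylnon-8-en-1-amine
Conditions: 4 (4 equiv), K2CO3, MeCN, 85 °C (sealed vessel)
Reagents that add atoms: none
Why: SN2 N-alkylation of a primary amine by a primary alkyl chloride, with the excess of 4 (recovered by distillation) holding back double alkylation.

Step 3
Reactants: 5 N-[3-(benzyloxy)propyl]-8-methylnon-8-en-1-amine; 6 dibenzoyl peroxide
Product: 7 O-benzoyl-N-[3-(benzyloxy)propyl]-N-(8-methylnon-8-en-1-yl)hydroxylamine
Conditions: K2HPO4 (1.5 equiv), DMF, rt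
Reagents that add atoms: none
Why: Buffered N-benzoyloxylation of a secondary amine by nucleophilic attack of nitrogen on the peroxide O–O bond, the standard preparation of O-benzoylhydroxylamines, which leaves the alkene and the benzyl ether untouched at room temperature.

Step 4
Reactants: 7 O-benzoyl-N-[3-(benzyloxy)propyl]-N-(8-methylnon-8-en-1-yl)hydroxylamine
Product: 9 (S)-1-[3-(benzyloxy)propyl]-3-methylazecane, via alkylcopper intermediate 8 (not isolated)
Conditions: Cu(OAc)2 (10 mol %), (R)-DTBM-SEGPHOS (11 mol %), PPh3 (11 mol %), (MeO)2MeSiH (3 equiv), THF, 40 °C; 7 added by syringe pump over 20 h (final 0.005 M); aq. Na2CO3 work-up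
Reagents that add atoms: none
Why: Proposed new method: the bisphosphine-bound copper hydride formed from Cu(OAc)2 and the silane inserts C2=C3 of 7 with copper on the terminal C2 and hydride on C3 to give the primary alkylcopper 8, whose C2–Cu bond is then aminated by the electrophilic nitrogen of its own N–O benzoate, after which the silane converts the copper benzoate back into the hydride. The closest known reaction type is the intermolecular CuH-catalysed enantioselective anti-Markovnikov hydroamination of 1,1-disubstituted alkenes with O-benzoylhydroxylamines, which has not been run intramolecularly to a medium ring. The azecane closes head to tail at N1–C2, formally 10-exo-tet at nitrogen, because the departing benzoate oxygen stays outside the new ring. C3 is set in the hydrocupration, where the chiral pocket of DTBM-SEGPHOS must tell the methyl group from the linear C4–C10 chain and so decides which alkene face receives hydride. Regioselectivity is secured by the 1,1-disubstitution of the alkene, which leaves only the CH2 terminus open to copper, and chemoselectivity by the absence of any other reducible π-bond, the benzyl ether being inert. Ring closure has to beat intermolecular amination and direct N–O reduction, which is why 7 is fed slowly into a solution that always holds more catalyst than free substrate, and any 5 regenerated by N–O reduction can be returned to step 3.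

Step 5
Reactants: 9 (S)-1-[3-(benzyloxy)propyl]-3-methylazecane
Product: 10 3-[(3S)-3-methylazecan-1-yl]propan-1-ol
Conditions: H2 (1 atm), Pd(OH)2/C, MeOH–AcOH (10:1), rt; basic work-up
Reagents that add atoms: none
Why: Catalytic hydrogenolysis of a benzyl ether, with the acidic cosolvent protonating N1 so that the amine does not poison palladium, and with C3, which is neither benzylic nor allylic, left unchanged.

Step 6
Reactants: 10 3-[(3S)-3-methylazecan-1-yl]propan-1-ol
Product: 11 (3S)-1-(3-chloropropyl)-3-methylazecane hydrochloride
Conditions: SOCl2 (1.5 equiv), CH2Cl2, 0 °C to reflux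
Reagents that add atoms: thionyl chloride, O=S(Cl)Cl
Why: Deoxychlorination of a primary alcohol with SOCl2 (SN2 by chloride), the usual route to 3-chloropropylamine hydrochlorides, in which the HCl formed keeps N1 protonated and the product storable.

Step 7
Reactants: 12 6,7-dimethoxyquinoline
Product: 13 5-bromo-6,7-dimethoxyquinoline
Conditions: NBS (1.0 equiv), CF3CO2H, 0 °C to rt
Reagents that add atoms: N-bromosuccinimide, O=C1CCC(=O)N1Br
Why: Electrophilic aromatic bromination of the protonated quinoline, in which the 7-methoxy group is drained by through-conjugation with N1–H+ and the 6-methoxy group therefore directs bromine to its only free ortho position, the alpha-type C5, as is known for 6-methoxyquinoline.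

Step 8
Reactants: 13 5-bromo-6,7-dimethoxyquinoline
Product: 14 6,7-dimethoxy-5-(4,4,5,5-tetramethyl-1,3,2-dioxaborolan-2-yl)quinoline
Conditions: B2pin2 (1.2 equiv), PdCl2(dppf) (5 mol %), KOAc (3 equiv), 1,4-dioxane, 95 °C
Reagents that add atoms: bis(pinacolato)diboron, CC1(C)OB(OC1(C)C)B1OC(C)(C)C(C)(C)O1
Why: Miyaura borylation of an aryl bromide, which tolerates the methoxy groups and the quinoline nitrogen and is established for ortho-alkoxy, peri-hindered bromides of the 1-bromo-2-methoxynaphthalene type.

Step 9
Reactants: 15 1-(triisopropylsilyl)pyrrole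
Product: 16 3,4-dibromo-1-(triisopropylsilyl)pyrrole
Conditions: NBS (2.0 equiv), THF, −78 °C to rt
Reagents that add atoms: N-bromosuccinimide, O=C1CCC(=O)N1Br
Why: Electrophilic bromination of an N-silylpyrrole, in which the bulky triisopropylsilyl group screens C2 and C5 so that both bromine atoms enter at C3 and C4.

Step 10
Reactants: 16 3,4-dibromo-1-(triisopropylsilyl)pyrrole; 14 6,7-dimethoxy-5-(4,4,5,5-tetramethyl-1,3,2-dioxaborolan-2-yl)quinoline (2.5 equiv)
Product: 18 3,4-bis(6,7-dimethoxyquinolin-5-yl)-1H-pyrrole, via N-TIPS-diarylpyrrole 17 (not isolated)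
Conditions: Pd(OAc)2 (5 mol %), SPhos (10 mol %), K3PO4 (4 equiv), toluene–H2O (10:1), 100 °C; then Bu4NF, THF, rt
Reagents that add atoms: none
Why: Twofold Suzuki–Miyaura coupling with a bulky electron-rich biarylphosphine suited to di-ortho-substituted partners, followed by fluoride cleavage of the N–Si bond so that material that has partly lost silicon under the aqueous base also converges on 18.

Step 11
Reactants: 18 3,4-bis(6,7-dimethoxyquinolin-5-yl)-1H-pyrrole; 11 (3S)-1-(3-chloropropyl)-3-methylazecane hydrochloride
Product: 19 (3S)-1-{3-[3,4-bis(6,7-dimethoxyquinolin-5-yl)-1H-pyrrol-1-yl]propyl}-3-methylazecane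
Conditions: powdered KOH (5 equiv), DMSO, rt to 40 °C; 11 (1.5 equiv)
Reagents that add atoms: none
Why: Classical N-alkylation of a pyrrole in KOH/DMSO with a 3-chloropropylamine (SN2), in which the deprotonated pyrrole nitrogen far outruns the neutral quinoline nitrogens as nucleophile.

Step 12
Reactants: 19 tetra-O-methyl derivative of the target
Product: 20 target
Conditions: BBr3 (12 equiv), CH2Cl2, −78 °C to rt; then H2O, pH 7 buffer, under Ar
Reagents that add atoms: none
Why: Lewis-acid cleavage of aryl methyl ethers with BBr3, with extra equivalents covering the three basic nitrogens, air excluded to protect the catechols, and no bond at C3 involved.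

**Compound list**
1 | 2-methylallylmagnesium chloride (solution in THF) | C=C(C)C[Mg]Cl | starting material
2 | 1-bromo-6-chlorohexane | ClCCCCCCBr | starting material
3 | 9-chloro-2-methylnon-1-ene | C=C(C)CCCCCCCCl | intermediate
4 | 3-(benzyloxy)propan-1-amine | NCCCOCc1ccccc1 | starting material
5 | N-[3-(benzyloxy)propyl]-8-methylnon-8-en-1-amine | C=C(C)CCCCCCCNCCCOCc1ccccc1 | intermediate
6 | dibenzoyl peroxide | O=C(OOC(=O)c1ccccc1)c1ccccc1 | starting material
7 | O-benzoyl-N-[3-(benzyloxy)propyl]-N-(8-methylnon-8-en-1-yl)hydroxylamine | C=C(C)CCCCCCCN(CCCOCc1ccccc1)OC(=O)c1ccccc1 | intermediate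
8 | [(2S)-9-{(benzoyloxy)[3-(benzyloxy)propyl]amino}-2-methylnonyl]copper, bisphosphine ligand omitted | C[C@H](C[Cu])CCCCCCCN(CCCOCc1ccccc1)OC(=O)c1ccccc1 | intermediate
9 | (S)-1-[3-(benzyloxy)propyl]-3-methylazecane | C[C@H]1CCCCCCCN(CCCOCc2ccccc2)C1 | intermediate
10 | 3-[(3S)-3-methylazecan-1-yl]propan-1-ol | C[C@H]1CCCCCCCN(CCCO)C1 | intermediate
11 | (3S)-1-(3-chloropropyl)-3-methylazecane hydrochloride | C[C@H]1CCCCCCCN(CCCCl)C1.Cl | intermediate
12 | 6,7-dimethoxyquinoline | COc1cc2ncccc2cc1OC | starting material
13 | 5-bromo-6,7-dimethoxyquinoline | COc1cc2ncccc2c(Br)c1OC | intermediate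
14 | 6,7-dimethoxy-5-(4,4,5,5-tetramethyl-1,3,2-dioxaborolan-2-yl)quinoline | COc1cc2ncccc2c(B2OC(C)(C)C(C)(C)O2)c1OC | intermediate
15 | 1-(triisopropylsilyl)pyrrole | CC(C)[Si](C(C)C)(C(C)C)n1cccc1 | starting material
16 | 3,4-dibromo-1-(triisopropylsilyl)pyrrole | CC(C)[Si](C(C)C)(C(C)C)n1cc(Br)c(Br)c1 | intermediate
17 | 3,4-bis(6,7-dimethoxyquinolin-5-yl)-1-(triisopropylsilyl)pyrrole | CC(C)[Si](C(C)C)(C(C)C)n1cc(-c2c(OC)c(OC)cc3ncccc23)c(-c2c(OC)c(OC)cc3ncccc23)c1 | intermediate
18 | 3,4-bis(6,7-dimethoxyquinolin-5-yl)-1H-pyrrole | c1c(-c2c(OC)c(OC)cc3ncccc23)c(-c2c(OC)c(OC)cc3ncccc23)c[nH]1 | intermediate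
19 | (3S)-1-{3-[3,4-bis(6,7-dimethoxyquinolin-5-yl)-1H-pyrrol-1-yl]propyl}-3-methylazecane | C[C@H]1CCCCCCCN(CCCn2cc(-c3c(OC)c(OC)cc4ncccc34)c(-c3c(OC)c(OC)cc4ncccc34)c2)C1 | intermediate
20 | 5,5'-{1-[3-((3S)-3-methylazecan-1-yl)propyl]-1H-pyrrole-3,4-diyl}bis(quinoline-6,7-diol) | C[C@H]1CCCCCCCN(CCCn2cc(-c3c(O)c(O)cc4ncccc34)c(-c3c(O)c(O)cc4ncccc34)c2)C1 | target

**Totals**
Total step count: 12. Longest linear sequence: 8 steps (steps 1–6, 11, 12).

**Steps most likely to fail**

1. Step 4.
- The copper hydride may reduce the N–O bond faster than it adds to the alkene.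
- Transannular strain in the forming ten-membered ring may slow C–N bond formation so much that intermolecular amination (oligomerisation) or protodemetalation takes over.
- The ligand may discriminate poorly between methyl and the unbranched chain, which would erode the enantiomeric purity at C3. The benzyl chromophore of 9 allows this to be read by chiral HPLC.

The fallback uses only known chemistry, sets out from 4 and comes back at 9. Amine 4 (in excess) is monoalkylated with 6-bromohex-1-ene (K2CO3, MeCN) to N-[3-(benzyloxy)propyl]hex-5-en-1-amine F1. This is acylated with commercial (S)-2-methylpent-4-enoic acid (EDC·HCl, HOBt, CH2Cl2) to (2S)-N-[3-(benzyloxy)propyl]-N-(hex-5-en-1-yl)-2-methylpent-4-enamide F2. Ring-closing metathesis with the second-generation Grubbs catalyst, RuCl2(=CHPh)(PCy3)(SIMes), in dilute refluxing CH2Cl2 closes C5=C6 to (3S)-1-[3-(benzyloxy)propyl]-3-methyl-3,4,7,8,9,10-hexahydroazecin-2(1H)-one F3. The alkene is saturated with H2 and RhCl(PPh3)3, which spares the benzyl ether, to give (3S)-1-[3-(benzyloxy)propyl]-3-methylazecan-2-one F4. LiAlH4 in THF then reduces the lactam to 9. In this path C3 is bought with the acid and the ring is closed far from it.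

2. Step 10. Protodeboronation of the hindered boronate 14 may outrun transmetalation, and the sequence may stall after the first coupling, when the remaining C–Br bond is flanked by a bulky quinolinyl group. The fallback reverses the polarity of the partners, sets out from 16 (with 13 as the second partner, so that step 8 is dropped) and comes back at 17. Dibromide 16 is borylated with pinacolborane (PdCl2(MeCN)2, SPhos, Et3N, 1,4-dioxane, 80 °C) to 3,4-bis(4,4,5,5-tetramethyl-1,3,2-dioxaborolan-2-yl)-1-(triisopropylsilyl)pyrrole F5. This is coupled with two equivalents of bromide 13 (Pd(OAc)2, SPhos, K3PO4, toluene–H2O) to 17, and 17 is desilylated as in step 10. The hindered component then enters by oxidative addition instead of transmetalation.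

3. Step 7. Bromine may attack C8 in competition with C5, or the activated ring may be brominated twice. The fallback installs the halogen through nitrogen, sets out from 12 and comes back at 13. Nitration of the fully protonated quinoline (HNO3, H2SO4, 0 °C) stops after one substitution because the nitro group deactivates the ring, and should give crystalline 6,7-dimethoxy-5-nitroquinoline F6. Hydrogenation (H2, Pd/C, EtOH) gives 6,7-dimethoxyquinolin-5-amine F7, which can be freed from any chelating 8-amino isomer. Diazotisation (NaNO2, aq. HBr, 0 °C) gives 6,7-dimethoxyquinoline-5-diazonium bromide F8, and the Sandmeyer reaction with CuBr gives 13.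

**Further compounds**
F1 | step 4 | N-[3-(benzyloxy)propyl]hex-5-en-1-amine | C=CCCCCNCCCOCc1ccccc1
F2 | step 4 | (2S)-N-[3-(benzyloxy)propyl]-N-(hex-5-en-1-yl)-2-methylpent-4-enamide | C=CC[C@H](C)C(=O)N(CCCCC=C)CCCOCc1ccccc1
F3 | step 4 | (3S)-1-[3-(benzyloxy)propyl]-3-methyl-3,4,7,8,9,10-hexahydroazecin-2(1H)-one (C5=C6 alkene, either geometry) | C[C@H]1CC=CCCCCN(CCCOCc2ccccc2)C1=O
F4 | step 4 | (3S)-1-[3-(benzyloxy)propyl]-3-methylazecan-2-one | C[C@H]1CCCCCCCN(CCCOCc2ccccc2)C1=O
F5 | step 10 | 3,4-bis(4,4,5,5-tetramethyl-1,3,2-dioxaborolan-2-yl)-1-(triisopropylsilyl)pyrrole | CC(C)[Si](C(C)C)(C(C)C)n1cc(B2OC(C)(C)C(C)(C)O2)c(B2OC(C)(C)C(C)(C)O2)c1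
F6 | step 7 | 6,7-dimethoxy-5-nitroquinoline | COc1cc2ncccc2c([N+](=O)[O-])c1OC
F7 | step 7 | 6,7-dimethoxyquinolin-5-amine | COc1cc2ncccc2c(N)c1OC
F8 | step 7 | 6,7-dimethoxyquinoline-5-diazonium bromide | COc1cc2ncccc2c([N+]#N)c1OC.[Br-]
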